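**Retrosynthetic overview**

1. Target 30 ⇐ desilylation of 29 ⇐ 28. Ring A is closed last by a Dieckmann bond C2–C3 between an axial CO2Me on C1 and an axial acyl chain on C5.
2. 28 ⇐ 21. C5 is made quaternary by C-acylation, then C-alkylation with (S)-lavandulyl iodide anti to the C1 ester.
3. Key step, 21 ⇐ 19. Ring B and the C1–C8 bond (two adjacent quaternary carbons) come from a hydrogen-atom-transfer radical cyclisation of the isopropenyl group of an (R)-lavandulyl unit onto the tricarbonyl carbon C1.
4. 19 ⇐ methyl acetoacetate dianion + (R)-lavandulyl iodide, then C-aroylation with an acid chloride built from catechol.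
5. Both lavandulyl antipodes ⇐ one racemic lavandulol (methyl 3-methylbut-2-enoate + prenyl bromide) by lipase kinetic resolution, stopped short of half conversion for the (S)-alcohol and run past it for the (R)-alcohol. Ring order: ring B first, ring A last.

Assumption: porcine pancreas lipase acylates (S)-lavandulol faster than (R)-lavandulol; if the opposite holds, steps 3 and 4 exchange the enantiomer they deliver, with no change in step count.

Atom labels C1–C9 are the bicyclo[3.3.1]nonane positions of the target: C1 aroyl bridgehead, C5 lavandulyl bridgehead, C7 prenyl-bearing CH, C8 CMe2, C9 bridging ketone.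

**Route**

Step 1
Reactants: 1 methyl 3-methylbut-2-enoate; 2 1-bromo-3-methylbut-2-ene (prenyl bromide)
Product: 4 methyl (±)-5-methyl-2-(prop-1-en-2-yl)hex-4-enoate (racemic methyl lavandulate), via lithium dienolate 3 (not isolated)
Conditions: LiN(iPr)2, THF–DMPU, −78 °C; then 2, −78 → 0 °C
Reagents that add atoms: lithium diisopropylamide, [Li+].CC(C)[N-]C(C)C (lithium of 3 only)
Why: γ-Deprotonation gives the extended dienolate 3, which the allylic bromide alkylates at the α-carbon (deconjugative dienolate alkylation), giving the racemic lavandulyl skeleton.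

Step 2
Reactants: 4 methyl (±)-lavandulate
Product: 5 (±)-5-methyl-2-(prop-1-en-2-yl)hex-4-en-1-ol (racemic lavandulol)
Conditions: LiAlH4, Et2O, 0 °C; aqueous work-up
Reagents that add atoms: none
Why: Hydride reduction of the ester to the primary alcohol leaves the isolated alkenes untouched; the material is still racemic.

Step 3
Reactants: 5 (±)-lavandulol
Product: 7 (S)-lavandulol [(2S)-5-methyl-2-(prop-1-en-2-yl)hex-4-en-1-ol], via (S)-lavandulyl hydrogen succinate 6 (not isolated)
Conditions: porcine pancreas lipase, succinic anhydride (0.45 equiv), tBuOMe, 25 °C, to about 40 % conversion; filter; extract 6 into cold 0.5 M aq. NaOH; aqueous phase, more NaOH, 25 °C; extract with Et2O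
Reagents that add atoms: succinic anhydride, O=C1CCC(=O)O1 (succinyl group of 6 only)
Why: Lipase kinetic resolution by enantioselective acylation turns the faster-reacting (S)-alcohol into the hemisuccinate 6, which is drawn into aqueous base away from the unreacted alcohol and saponified there, so the stereocentre of 7 is fixed by the enzyme and stopping early keeps its ee high.

Step 4
Reactants: 5 (±)-lavandulol
Product: 8 (R)-lavandulol [(2R)-5-methyl-2-(prop-1-en-2-yl)hex-4-en-1-ol]
Conditions: porcine pancreas lipase, succinic anhydride (0.7 equiv), tBuOMe, 25 °C, to about 60 % conversion; filter; wash with cold 0.5 M aq. NaOH; concentrate the organic phase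
Reagents that add atoms: none
Why: The same lipase kinetic resolution run past half conversion consumes all of the (S)-alcohol, so the slower-reacting (R)-alcohol is the only alcohol left, in high ee, once the hemisuccinate is washed out with base; the R-enriched alcohol left in the organic phase of step 3 can be added to this charge.

Step 5
Reactants: 9 catechol (benzene-1,2-diol)
Product: 10 1,2-bis(triisopropylsilyloxy)benzene
Conditions: iPr3SiCl, imidazole, DMF, 25 → 50 °C
Reagents that add atoms: triisopropylsilyl chloride, CC(C)[Si](Cl)(C(C)C)C(C)C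
Why: Silylation of both phenols gives base-stable, fluoride-labile ethers that survive every later step.

Step 6
Reactants: 10 1,2-bis(triisopropylsilyloxy)benzene
Product: 11 4-bromo-1,2-bis(triisopropylsilyloxy)benzene
Conditions: N-bromosuccinimide, MeCN, 0 → 25 °C
Reagents that add atoms: N-bromosuccinimide, BrN1C(=O)CCC1=O
Why: Electrophilic aromatic bromination goes para to a silyloxy group because the positions ortho to oxygen are shielded by the bulky silyl ethers.

Step 7
Reactants: 11 4-bromo-1,2-bis(triisopropylsilyloxy)benzene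
Product: 13 3,4-bis(triisopropylsilyloxy)benzoic acid, via aryllithium 12 (not isolated)
Conditions: n-BuLi, THF, −78 °C; CO2; cold aq. HCl
Reagents that add atoms: carbon dioxide, O=C=O; n-butyllithium, [Li]CCCC (lithium of 12 only)
Why: Bromine–lithium exchange and carboxylation; lithium is not ortho to a silyloxy group, so no silyl migration occurs.

Step 8
Reactants: 8 (R)-lavandulol; 14 methyl acetoacetate (methyl 3-oxobutanoate)
Product: 17 methyl (6R)-9-methyl-3-oxo-6-(prop-1-en-2-yl)dec-8-enoate, via (R)-lavandulyl iodide 15 (not isolated), via dilithium acetoacetate dianion 16 (not isolated)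
Conditions: 8: PPh3, iodine, imidazole, CH2Cl2, 0 °C (crude 15); 14: LiN(iPr)2 (2.1 equiv), THF, 0 °C; then 15, 0 → 25 °C; cold aq. HCl
Reagents that add atoms: iodine, II (iodine of 15 only); lithium diisopropylamide, [Li+].CC(C)[N-]C(C)C (lithium of 16 only)
Why: Appel iodination followed by Weiler γ-alkylation of the acetoacetate dianion at its terminal carbon (future C5); the stereocentre (future C7) is next to the reacting CH2 and is untouched.

Step 9
Reactants: 13 3,4-bis(triisopropylsilyloxy)benzoic acid; 17 methyl (6R)-9-methyl-3-oxo-6-(prop-1-en-2-yl)dec-8-enoate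
Product: 19 methyl (6R)-2-[3,4-bis(triisopropylsilyloxy)benzoyl]-9-methyl-3-oxo-6-(prop-1-en-2-yl)dec-8-enoate (C2 epimers and enol forms), via aroyl chloride 18 (not isolated)
Conditions: 13: (COCl)2, DMF (cat.), CH2Cl2, 25 °C (crude 18); 17: MgCl2, Et3N, MeCN, 0 °C; then 18, 0 → 25 °C
Reagents that add atoms: oxalyl chloride, ClC(=O)C(=O)Cl (chlorine of 18 only)
Why: Magnesium-chelate-directed C-acylation of a β-keto ester by an acid chloride (Rathke conditions) gives the tricarbonyl methine; its central carbon (future C1) is enolised and carries no fixed configuration.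

Step 10
Reactants: 19 methyl (6R)-2-[3,4-bis(triisopropylsilyloxy)benzoyl]-9-methyl-3-oxo-6-(prop-1-en-2-yl)dec-8-enoate
Product: 21 methyl (1R,5R)-1-[3,4-bis(triisopropylsilyloxy)benzoyl]-6,6-dimethyl-5-(3-methylbut-2-en-1-yl)-2-oxocyclohexane-1-carboxylate, via tertiary radical 20 (not isolated)
Conditions: Co(salen) [N,N′-bis(3,5-di-tert-butylsalicylidene)ethylenediaminocobalt, C32H46CoN2O2] (5 mol %), N-fluoro-2,4,6-trimethylpyridinium triflate, PhSiH3, acetone, 0 °C
Reagents that add atoms: none
Why: Proposed new method: a trivalent cobalt hydride (from the divalent Co(salen) complex, the N-fluoropyridinium oxidant and PhSiH3) transfers a hydrogen atom to the 1,1-disubstituted isopropenyl alkene faster than to the trisubstituted prenyl alkene, giving tertiary radical 20, which forms the C1–C8 bond by 6-exo attack on the chelated enol carbon C1 (directly, with oxidation of the resulting ketyl-type radical, or after radical–polar crossover through a tetravalent alkylcobalt) through a chair transition state with the prenyl group equatorial and the hydrogen-bonded aroyl group equatorial, so the ester ends axial and C1 is set relative to the lavandulol-derived centre; the closest known reaction types are Co(salen)-catalysed hydrogen-atom-transfer hydrofunctionalisation of unactivated alkenes and the intramolecular Markovnikov hydroalkylation of alkenes by 1,3-dicarbonyl compounds.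

Step 11
Reactants: 22 acetic acid; 2 1-bromo-3-methylbut-2-ene
Product: 24 5-methylhex-4-enoic acid, via dilithium acetate dianion 23 (not isolated)
Conditions: LiN(iPr)2 (2.1 equiv), THF–DMPU, 0 °C; then 2, 0 → 25 °C; aq. HCl
Reagents that add atoms: lithium diisopropylamide, [Li+].CC(C)[N-]C(C)C (lithium of 23 only)
Why: Alkylation of the acetic acid enediolate with the allylic bromide gives the C3–C4 unit with the C3 prenyl group already attached.

Step 12
Reactants: 21 methyl (1R,5R)-1-[3,4-bis(triisopropylsilyloxy)benzoyl]-6,6-dimethyl-5-(3-methylbut-2-en-1-yl)-2-oxocyclohexane-1-carboxylate; 24 5-methylhex-4-enoic acid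
Product: 26 methyl (1R,5S)-1-[3,4-bis(triisopropylsilyloxy)benzoyl]-6,6-dimethyl-5-(3-methylbut-2-en-1-yl)-3-(5-methylhex-4-enoyl)-2-oxocyclohexane-1-carboxylate (ring carbon 3 epimerisable, largely enolised), via 5-methylhex-4-enoyl chloride 25 (not isolated)
Conditions: 24: (COCl)2, DMF (cat.), CH2Cl2 (crude 25); 21: MgBr2·OEt2, iPr2NEt, CH2Cl2, 25 °C; then 25
Reagents that add atoms: oxalyl chloride, ClC(=O)C(=O)Cl (chlorine of 25 only)
Why: Soft enolisation and C-acylation of the ketone at its only enolisable position (C5 of the target) gives the magnesium-chelated β-diketone without a strong base that could cleave the tricarbonyl carbon C1.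

Step 13
Reactants: 26 methyl (1R,5S)-1-[3,4-bis(triisopropylsilyloxy)benzoyl]-6,6-dimethyl-5-(3-methylbut-2-en-1-yl)-3-(5-methylhex-4-enoyl)-2-oxocyclohexane-1-carboxylate; 7 (S)-lavandulol
Product: 28 methyl (1S,3R,5S)-1-[3,4-bis(triisopropylsilyloxy)benzoyl]-6,6-dimethyl-5-(3-methylbut-2-en-1-yl)-3-(5-methylhex-4-enoyl)-3-[(2R)-5-methyl-2-(prop-1-en-2-yl)hex-4-en-1-yl]-2-oxocyclohexane-1-carboxylate, via (S)-lavandulyl iodide 27 (not isolated)
Conditions: 7: PPh3, iodine, imidazole, CH2Cl2, 0 °C (crude 27); 26: Cs2CO3, DMF, then 27, 50 °C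
Reagents that add atoms: iodine, II (iodine of 27 only)
Why: SN2 C-alkylation of the caesium β-diketonate creates the quaternary centre C5; the iodide enters anti to the axial ester on C1 (the syn face is 1,3-diaxially shielded), so the lavandulyl group ends equatorial and the acyl chain axial, cis to the ester.

Step 14
Reactants: 28 methyl (1S,3R,5S)-1-[3,4-bis(triisopropylsilyloxy)benzoyl]-6,6-dimethyl-5-(3-methylbut-2-en-1-yl)-3-(5-methylhex-4-enoyl)-3-[(2R)-5-methyl-2-(prop-1-en-2-yl)hex-4-en-1-yl]-2-oxocyclohexane-1-carboxylate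
Product: 29 (1S,5R,7S)-1-[3,4-bis(triisopropylsilyloxy)benzoyl]-2-hydroxy-8,8-dimethyl-3,7-bis(3-methylbut-2-en-1-yl)-5-[(2R)-5-methyl-2-(prop-1-en-2-yl)hex-4-en-1-yl]bicyclo[3.3.1]non-2-ene-4,9-dione
Conditions: LiN(SiMe3)2 (2.2 equiv), THF, −78 → 0 °C; cold aq. HCl
Reagents that add atoms: none
Why: Dieckmann condensation: the enolate of the axial acyl chain (the only enolisable site) attacks the syn-axial ester on C1 and closes ring A, driven by deprotonation of the new β-diketone at C3; both bridgeheads were fixed earlier and are not touched.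

Step 15
Reactants: 29 the bis(triisopropylsilyl) ether of the target
Product: 30 (1S,5R,7S)-1-(3,4-dihydroxybenzoyl)-2-hydroxy-8,8-dimethyl-3,7-bis(3-methylbut-2-en-1-yl)-5-[(2R)-5-methyl-2-(prop-1-en-2-yl)hex-4-en-1-yl]bicyclo[3.3.1]non-2-ene-4,9-dione (target)
Conditions: Bu4NF, AcOH, THF, 0 °C
Reagents that add atoms: none
Why: Buffered fluoride cleaves both aryl silyl ethers under conditions mild enough for the enolised triketone and the four alkenes; no stereocentre is involved.

**Compound list**

1 | methyl 3-methylbut-2-enoate | COC(=O)C=C(C)C | starting material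
2 | 1-bromo-3-methylbut-2-ene (prenyl bromide) | CC(C)=CCBr | starting material
3 | lithium dienolate of 1 | [Li+].COC([O-])=CC(C)=C | intermediate
4 | methyl (±)-5-methyl-2-(prop-1-en-2-yl)hex-4-enoate | COC(=O)C(CC=C(C)C)C(C)=C | intermediate
5 | (±)-lavandulol | OCC(CC=C(C)C)C(C)=C | intermediate
6 | (S)-lavandulyl hydrogen succinate [4-{[(2S)-5-methyl-2-(prop-1-en-2-yl)hex-4-en-1-yl]oxy}-4-oxobutanoic acid; carried as its sodium salt in the aqueous extract] | OC(=O)CCC(=O)OC[C@H](C(C)=C)CC=C(C)C | intermediate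
7 | (S)-lavandulol | OC[C@H](C(C)=C)CC=C(C)C | intermediate
8 | (R)-lavandulol | OC[C@@H](C(C)=C)CC=C(C)C | intermediate
9 | catechol | Oc1ccccc1O | starting material
10 | 1,2-bis(triisopropylsilyloxy)benzene | CC(C)[Si](C(C)C)(C(C)C)Oc1ccccc1O[Si](C(C)C)(C(C)C)C(C)C | intermediate
11 | 4-bromo-1,2-bis(triisopropylsilyloxy)benzene | CC(C)[Si](C(C)C)(C(C)C)Oc1ccc(Br)cc1O[Si](C(C)C)(C(C)C)C(C)C | intermediate
12 | [3,4-bis(triisopropylsilyloxy)phenyl]lithium | [Li]c1ccc(O[Si](C(C)C)(C(C)C)C(C)C)c(O[Si](C(C)C)(C(C)C)C(C)C)c1 | intermediate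
13 | 3,4-bis(triisopropylsilyloxy)benzoic acid | OC(=O)c1ccc(O[Si](C(C)C)(C(C)C)C(C)C)c(O[Si](C(C)C)(C(C)C)C(C)C)c1 | intermediate
14 | methyl acetoacetate | COC(=O)CC(C)=O | starting material
15 | (R)-lavandulyl iodide [(2R)-1-iodo-5-methyl-2-(prop-1-en-2-yl)hex-4-ene] | IC[C@@H](C(C)=C)CC=C(C)C | intermediate
16 | dilithium dianion of methyl acetoacetate | [Li+].[Li+].COC([O-])=CC(=C)[O-] | intermediate
17 | methyl (6R)-9-methyl-3-oxo-6-(prop-1-en-2-yl)dec-8-enoate | COC(=O)CC(=O)CC[C@@H](C(C)=C)CC=C(C)C | intermediate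
18 | 3,4-bis(triisopropylsilyloxy)benzoyl chloride | ClC(=O)c1ccc(O[Si](C(C)C)(C(C)C)C(C)C)c(O[Si](C(C)C)(C(C)C)C(C)C)c1 | intermediate
19 | methyl (6R)-2-[3,4-bis(triisopropylsilyloxy)benzoyl]-9-methyl-3-oxo-6-(prop-1-en-2-yl)dec-8-enoate | COC(=O)C(C(=O)c1ccc(O[Si](C(C)C)(C(C)C)C(C)C)c(O[Si](C(C)C)(C(C)C)C(C)C)c1)C(=O)CC[C@@H](C(C)=C)CC=C(C)C | intermediate
20 | tertiary radical from 19 (radical at the former isopropenyl carbon, same configuration at C6) | COC(=O)C(C(=O)c1ccc(O[Si](C(C)C)(C(C)C)C(C)C)c(O[Si](C(C)C)(C(C)C)C(C)C)c1)C(=O)CC[C@@H]([C](C)C)CC=C(C)C | intermediate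
21 | methyl (1R,5R)-1-[3,4-bis(triisopropylsilyloxy)benzoyl]-6,6-dimethyl-5-(3-methylbut-2-en-1-yl)-2-oxocyclohexane-1-carboxylate | C1C[C@H](CC=C(C)C)C(C)(C)[C@@](C(=O)c2ccc(O[Si](C(C)C)(C(C)C)C(C)C)c(O[Si](C(C)C)(C(C)C)C(C)C)c2)(C(=O)OC)C1=O | intermediate
22 | acetic acid | CC(=O)O | starting material
23 | dilithium dianion of acetic acid | [Li+].[Li+].C=C([O-])[O-] | intermediate
24 | 5-methylhex-4-enoic acid | CC(C)=CCCC(=O)O | intermediate
25 | 5-methylhex-4-enoyl chloride | CC(C)=CCCC(=O)Cl | intermediate
26 | methyl (1R,5S)-1-[3,4-bis(triisopropylsilyloxy)benzoyl]-6,6-dimethyl-5-(3-methylbut-2-en-1-yl)-3-(5-methylhex-4-enoyl)-2-oxocyclohexane-1-carboxylate | CC(C)=CCCC(=O)C1C[C@H](CC=C(C)C)C(C)(C)[C@@](C(=O)c2ccc(O[Si](C(C)C)(C(C)C)C(C)C)c(O[Si](C(C)C)(C(C)C)C(C)C)c2)(C(=O)OC)C1=O | intermediate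
27 | (S)-lavandulyl iodide [(2S)-1-iodo-5-methyl-2-(prop-1-en-2-yl)hex-4-ene] | IC[C@H](C(C)=C)CC=C(C)C | intermediate
28 | methyl (1S,3R,5S)-1-[3,4-bis(triisopropylsilyloxy)benzoyl]-6,6-dimethyl-5-(3-methylbut-2-en-1-yl)-3-(5-methylhex-4-enoyl)-3-[(2R)-5-methyl-2-(prop-1-en-2-yl)hex-4-en-1-yl]-2-oxocyclohexane-1-carboxylate | C=C(C)[C@H](CC=C(C)C)C[C@]1(C(=O)CCC=C(C)C)C[C@H](CC=C(C)C)C(C)(C)[C@@](C(=O)c2ccc(O[Si](C(C)C)(C(C)C)C(C)C)c(O[Si](C(C)C)(C(C)C)C(C)C)c2)(C(=O)OC)C1=O | intermediate
29 | (1S,5R,7S)-1-[3,4-bis(triisopropylsilyloxy)benzoyl]-2-hydroxy-8,8-dimethyl-3,7-bis(3-methylbut-2-en-1-yl)-5-[(2R)-5-methyl-2-(prop-1-en-2-yl)hex-4-en-1-yl]bicyclo[3.3.1]non-2-ene-4,9-dione | C=C(C)[C@H](CC=C(C)C)C[C@]12C[C@H](CC=C(C)C)C(C)(C)[C@](C(=O)c3ccc(O[Si](C(C)C)(C(C)C)C(C)C)c(O[Si](C(C)C)(C(C)C)C(C)C)c3)(C1=O)C(O)=C(CC=C(C)C)C2=O | intermediate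
30 | (1S,5R,7S)-1-(3,4-dihydroxybenzoyl)-2-hydroxy-8,8-dimethyl-3,7-bis(3-methylbut-2-en-1-yl)-5-[(2R)-5-methyl-2-(prop-1-en-2-yl)hex-4-en-1-yl]bicyclo[3.3.1]non-2-ene-4,9-dione | C=C(C)[C@H](CC=C(C)C)C[C@]12C[C@H](CC=C(C)C)C(C)(C)[C@](C(=O)c3ccc(O)c(O)c3)(C1=O)C(O)=C(CC=C(C)C)C2=O | target

**Step count and risks**

Total step count: 15. Longest linear sequence: 10 steps (1, 2, 4, 8, 9, 10, 12, 13, 14, 15).

Steps most likely to fail:

Step 10 (the radical ring closure). The enol oxygen can capture C8 instead of C1 and give a six-membered cyclic enol ether; radical 20 can add 5-exo to C9; the prenyl alkene can take up the hydrogen atom. Fallback: it sets out from 19 and comes back at 21. The isopropenyl group is hydrated selectively under Mukaiyama conditions (cobalt bis(acetylacetonate), Co(C5H7O2)2, with divalent cobalt, PhSiH3, O2, iPrOH) to the tertiary alcohol methyl (6R)-2-[3,4-bis(triisopropylsilyloxy)benzoyl]-6-(2-hydroxypropan-2-yl)-9-methyl-3-oxodec-8-enoate F1. This is then ionised with catalytic bismuth triflate, Bi(O3SCF3)3, in CH2Cl2 at −20 °C; any O-alkylated enol ether re-ionises, so the tertiary cation alkylates C1 under thermodynamic control through the same chair arrangement and gives 21.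

Step 13 (quaternary C5). The β-branched primary iodide reacts slowly with a hindered, stabilised diketonate, so O-alkylation and base-induced deacylation can compete. Fallback: it sets out from 26 and 7 and comes back at 28. The iodide and the base are dropped and the alcohol 7 itself is used as electrophile in a Mitsunobu-type redox-condensation C-alkylation with cyanomethylenetributylphosphorane (Bu3P=CHCN) in toluene at 100 °C. The alkoxyphosphonium ion is attacked by the free diketone from the same unshielded face under neutral conditions; this fallback makes no new compound (F0).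

Step 14 (Dieckmann closure). The tricarbonyl carbon C1 is open to retro-Claisen cleavage by the methoxide that is released, and the ester is hindered. Fallback: it sets out from 28 and comes back at 29. The kinetic enolate of the acyl chain (LiN(SiMe3)2, THF, −78 °C) is quenched with N-bromosuccinimide to give the α-bromo ketone methyl 1-[3,4-bis(triisopropylsilyloxy)benzoyl]-3-(2-bromo-5-methylhex-4-enoyl)-6,6-dimethyl-5-(3-methylbut-2-en-1-yl)-3-[(2R)-5-methyl-2-(prop-1-en-2-yl)hex-4-en-1-yl]-2-oxocyclohexane-1-carboxylate (ring configurations as in 28, either epimer at the CHBr carbon) F2. Samarium diiodide, SmI2 (divalent samarium), in THF at −78 °C then reduces the C–Br bond to a trivalent samarium enolate, which adds to the neighbouring ester in a Reformatsky-type ring closure at low temperature and without free lithium alkoxide, giving 29.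

**Further compounds**

F1 | step 10 | methyl (6R)-2-[3,4-bis(triisopropylsilyloxy)benzoyl]-6-(2-hydroxypropan-2-yl)-9-methyl-3-oxodec-8-enoate | COC(=O)C(C(=O)c1ccc(O[Si](C(C)C)(C(C)C)C(C)C)c(O[Si](C(C)C)(C(C)C)C(C)C)c1)C(=O)CC[C@@H](C(C)(C)O)CC=C(C)C
F0 | step 13 | none | none
F2 | step 14 | methyl 1-[3,4-bis(triisopropylsilyloxy)benzoyl]-3-(2-bromo-5-methylhex-4-enoyl)-6,6-dimethyl-5-(3-methylbut-2-en-1-yl)-3-[(2R)-5-methyl-2-(prop-1-en-2-yl)hex-4-en-1-yl]-2-oxocyclohexane-1-carboxylate (ring configurations as in 28) | C=C(C)[C@H](CC=C(C)C)C[C@]1(C(=O)C(Br)CC=C(C)C)C[C@H](CC=C(C)C)C(C)(C)[C@@](C(=O)c2ccc(O[Si](C(C)C)(C(C)C)C(C)C)c(O[Si](C(C)C)(C(C)C)C(C)C)c2)(C(=O)OC)C1=O
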